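Retrosynthesis (atom labels follow abietane numbering of the target): after the O12 acetyl is taken back to O12 methyl, the C9–C10 bond of ring B is cut, which leaves a C10 bridgehead carboxylic acid facing the only free quinone carbon, C9.
Further cuts: quinone to trimethoxyarene, Z C6=C7 alkene to alkyne, C7–C8 (aryl iodide plus terminal alkyne), C6–C7 and C5–C6 (two one-carbon homologations of a C5 ketone), C10–C20 and O–C19 (formaldehyde aldol–lactonisation), C10–carboxyl, C4–methyl.
Forward: ring A is the starting cyclohexanone, the lactone ring is closed onto it, ring C is attached as an arene through the two-carbon arm and oxidised to the quinone, and ring B is closed last.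
Enabling feature: ring A and the C19–O–C20 lactone form a 3-oxabicyclo[3.3.1]nonan-2-one with C10 at a bridgehead, so a C10 radical cannot invert and, through the Z C6=C7 alkene on C5, reaches only quinone carbon C9.
Stereochemistry: C4 from an auxiliary-controlled methylation, C10 from C4 through the lactone bridge, C5 from equilibration of the C5 aldehyde, the alkene geometry from syn semi-hydrogenation.

Key step: step 14

Assumption: the lithiated D-valine tert-butyl ester enamine is taken to be methylated, under the HMPA/toluene protocol, on the face that leads to the (1S) keto ester; if the sense of induction is the opposite, the L-valine ester is used in the same way.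

Note on names: in the bicyclic names C1, C5 and C9 are C4, C10 and C5 of the target; CIP descriptors change along the route by priority only, the spatial arrangement is that of the SMILES.

Step 1
Reactants: 1 methyl 2-oxocyclohexane-1-carboxylate
Product: 2 tert-butyl (2R)-2-{[2-(methoxycarbonyl)cyclohex-1-en-1-yl]amino}-3-methylbutanoate
Conditions: D-valine tert-butyl ester, BF3·OEt2 (cat.), toluene, reflux, Dean–Stark trap
Reagents that add atoms: D-valine tert-butyl ester, CC(C)[C@@H](N)C(=O)OC(C)(C)C
Why: Acid-catalysed condensation of the ketone of a β-keto ester with a primary amine should give the hydrogen-bonded enamino ester (vinylogous carbamate formation), and the valine stereocentre is not touched.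

Step 2
Reactants: 2 enamino ester
Product: 4 methyl (1S)-1-methyl-2-oxocyclohexane-1-carboxylate, via imine 3 (not isolated)
Conditions: LiN(iPr)2, toluene, −78 °C; HMPA; MeI, −78 → −50 °C; then 1 M aq. HCl, rt
Reagents that add atoms: iodomethane, CI; water, O
Why: Alkylation of the lithiated chiral enamine: lithium is held by the enamine nitrogen and the ester carbonyls, the HMPA-capped chelate leaves one face of C4 open to iodomethane, and hydrolysis of imine 3 frees the ketone and returns the auxiliary, so the quaternary centre C4 is set by the valine auxiliary.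

Step 3
Reactants: 4 (1S) keto ester
Product: 5 1-tert-butyl 3-methyl (3S)-3-methyl-2-oxocyclohexane-1,3-dicarboxylate (both C1 epimers and the enol)
Conditions: LiN(SiMe3)2 (2.2 equiv), THF, −78 °C; Boc2O, −78 → 0 °C; aq. NH4Cl
Reagents that add atoms: di-tert-butyl dicarbonate, CC(C)(C)OC(=O)OC(=O)OC(C)(C)C
Why: Claisen-type C-acylation of the lithium enolate, which can form only towards the CH2 side (C10), by the dicarbonate; the second equivalent of base holds the product as its enolate, and C10 stays epimerisable at this stage.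

Step 4
Reactants: 5 keto diester
Product: 7 tert-butyl (1S,5R)-1-methyl-2,9-dioxo-3-oxabicyclo[3.3.1]nonane-5-carboxylate, via hydroxymethyl adduct 6 (not isolated)
Conditions: paraformaldehyde, DBU (0.3 equiv), THF, 4 Å molecular sieves, rt → 45 °C
Reagents that add atoms: formaldehyde (as paraformaldehyde), C=O
Why: Base-catalysed aldol addition of the β-keto ester to formaldehyde followed by transesterification: only the adduct with CH2OH cis to the C4 methyl ester can bridge to the δ-lactone, the other adduct returns by retro-aldol, so C10 is set by C4 through the lactone bridge, while the tert-butyl ester cannot be reached and survives.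

Step 5
Reactants: 7 keto lactone
Product: 10 tert-butyl (1S,5S,9S)-9-formyl-1-methyl-2-oxo-3-oxabicyclo[3.3.1]nonane-5-carboxylate (formyl group on the lactone side), via enol ether 8 (not isolated), via epimeric aldehyde 9 (not isolated)
Conditions: [Ph3PCH2OMe]Cl, KN(SiMe3)2, THF, 0 → 45 °C; then 2 M aq. HCl, THF, rt; then DBU (0.2 equiv), CH2Cl2, rt
Reagents that add atoms: (methoxymethyl)triphenylphosphonium chloride, COC[P+](c1ccccc1)(c1ccccc1)c1ccccc1.[Cl-]; water, O
Why: Wittig olefination of the non-enolisable bridging ketone with the small methoxymethylidene ylide, then hydrolysis of enol ether 8: protonation from the more open lactone face should first give epimer 9, and base equilibration through the enolate moves the formyl group over the flattened lactone ring, which carries one syn-axial hydrogen against two on the carbocyclic side, so C5 is set under thermodynamic control with a preference expected to be modest.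

Step 6
Reactants: 10 aldehyde (with residual 9)
Product: 11 tert-butyl (1S,5S,9S)-9-ethynyl-1-methyl-2-oxo-3-oxabicyclo[3.3.1]nonane-5-carboxylate
Conditions: MeC(O)C(N2)P(O)(OMe)2, K2CO3, MeOH, 0 °C → rt
Reagents that add atoms: dimethyl (1-diazo-2-oxopropyl)phosphonate, CC(=O)C(=[N+]=[N-])P(=O)(OC)OC
Why: Seyferth–Gilbert homologation in the Ohira–Bestmann form: under K2CO3/MeOH the aldehyde epimers interconvert, and the epimer with the formyl group on the lactone side is both the more stable and the more accessible one, so the alkyne should carry the C5 configuration of 10, which is fixed from here on.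

Step 7
Reactants: 12 1,2,4-trimethoxybenzene
Product: 14 2-(2,3,6-trimethoxyphenyl)propan-2-ol, via aryllithium 13 (not isolated)
Conditions: n-BuLi, THF, 0 °C; acetone, −78 °C → rt; aq. NH4Cl
Reagents that add atoms: acetone, CC(C)=O
Why: Directed ortho-metalation removes the hydrogen flanked by two methoxy groups (C3), and the aryllithium adds to acetone.

Step 8
Reactants: 14 tertiary benzylic alcohol
Product: 15 1,2,4-trimethoxy-3-(propan-2-yl)benzene
Conditions: Et3SiH, CF3CO2H, CH2Cl2, 0 °C → rt
Reagents that add atoms: none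
Why: Ionic hydrogenation: the tertiary benzylic alcohol ionises in CF3CO2H to a cumyl-type cation that takes hydride from the silane.

Step 9
Reactants: 15 isopropyl arene
Product: 16 1-iodo-2,4,5-trimethoxy-3-(propan-2-yl)benzene
Conditions: N-iodosuccinimide, CF3CO2H (cat.), MeCN, 0 °C → rt
Reagents that add atoms: N-iodosuccinimide, O=C1CCC(=O)N1I
Why: Electrophilic aromatic iodination at the one free position that is ortho to one methoxy group and para to another.

Step 10
Reactants: 11 terminal alkyne; 16 aryl iodide
Product: 17 tert-butyl (1S,5S,9S)-1-methyl-2-oxo-9-{[2,4,5-trimethoxy-3-(propan-2-yl)phenyl]ethynyl}-3-oxabicyclo[3.3.1]nonane-5-carboxylate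
Conditions: PdCl2(PPh3)2 (5 mol%), CuI (10 mol%), Et3N, THF, 50 °C
Reagents that add atoms: none
Why: Sonogashira coupling of a terminal alkyne with an electron-rich aryl iodide; the lactone, the tert-butyl ester and C5 are inert to the amine base.

Step 11
Reactants: 17 aryl alkyne
Product: 18 tert-butyl (1S,5S,9S)-1-methyl-2-oxo-9-{(Z)-2-[2,4,5-trimethoxy-3-(propan-2-yl)phenyl]ethenyl}-3-oxabicyclo[3.3.1]nonane-5-carboxylate
Conditions: H2 (1 atm), Pd/CaCO3 poisoned with Pb(OAc)2 (Lindlar catalyst), quinoline, EtOAc, rt
Reagents that add atoms: none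
Why: Lindlar semi-hydrogenation: syn delivery of hydrogen on the poisoned palladium surface gives the Z alkene and stops there.

Step 12
Reactants: 18 Z-alkenyl trimethoxyarene
Product: 19 tert-butyl (1S,5S,9S)-9-{(Z)-2-[4-methoxy-3,6-dioxo-5-(propan-2-yl)cyclohexa-1,4-dien-1-yl]ethenyl}-1-methyl-2-oxo-3-oxabicyclo[3.3.1]nonane-5-carboxylate
Conditions: (NH4)2Ce(NO3)6 (2.5 equiv), MeCN/H2O (2:1), 0 °C
Reagents that add atoms: water, O
Why: Oxidative demethylation by tetravalent cerium: the arene radical cation takes up water at the para-related methoxy carbons C11 and C14 to give the para-quinone, the C12 methoxy group stays as a vinylogous ester, and the tert-butyl ester and the lactone are not oxidisable.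

Step 13
Reactants: 19 quinone tert-butyl ester
Product: 20 (1S,5S,9S)-9-{(Z)-2-[4-methoxy-3,6-dioxo-5-(propan-2-yl)cyclohexa-1,4-dien-1-yl]ethenyl}-1-methyl-2-oxo-3-oxabicyclo[3.3.1]nonane-5-carboxylic acid
Conditions: CF3CO2H/CH2Cl2 (1:4), 0 °C → rt; product used at once
Reagents that add atoms: none
Why: Acidolysis of the tert-butyl ester (loss of the tert-butyl cation as isobutene) under anhydrous conditions that leave the lactone, the vinylogous ester and the Z alkene alone.

Step 14
Reactants: 20 bridgehead acid with Z-alkenyl methoxyquinone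
Product: 21 (4S,5R,10R)-12-methoxy-11,14-dioxoabieta-6,8,12-trien-19,20-olide
Conditions: AgNO3 (0.3 equiv), K2S2O8 (2.5 equiv), MeCN/H2O (1:1), 65 °C, 20 added slowly to a final 5 mM
Reagents that add atoms: none
Why: Persulfate oxidises monovalent silver to divalent silver, which takes an electron from the carboxylate of 20, and loss of CO2 leaves a pyramidal, nucleophilic tertiary radical at bridgehead C10 that adds to quinone carbon C9; the adduct radical, delocalised over C8, O14 and C6, is then oxidised and loses H9 to restore the quinone. The closest known reaction type is the silver/persulfate decarboxylative alkylation of quinones by tertiary and bridgehead carboxylic acids (a Minisci-type radical substitution), of which ring-forming intramolecular cases are known. Ring B closes in the 6-endo-trig mode across the s-cis array C5–C6=C7–C8=C9. The new quaternary centre C10 is controlled by the bicycle alone: the radical sits at the bridgehead of the 3-oxabicyclo[3.3.1]nonan-2-one, its single exo orbital points where the carboxyl stood, and C4 and C5 are not touched. The step needs bonding at C9 and not 5-exo ipso attack at C8; C9 is the only unsubstituted quinone carbon, bonding at C8 would join two fully substituted carbons in a spiro-cyclopentene, and that adduct cannot lose hydrogen and can only fragment back. The Z alkene holds C9 within reach of C10 (an E alkene could not close) and high dilution suppresses intermolecular alkylation.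

Step 15
Reactants: 21 12-O-methyl quinone
Product: 22 (4S,5R,10R)-12-hydroxy-11,14-dioxoabieta-6,8,12-trien-19,20-olide
Conditions: 2 M aq. HCl, 1,4-dioxane, 60 °C
Reagents that add atoms: water, O
Why: Acid hydrolysis of the vinylogous methyl ester by addition of water at C12 and loss of methanol; the lactone is held closed by the 1,3-diaxial C19/C20 pair and no stereocentre is touched.

Step 16
Reactants: 22 hydroxyquinone
Product: 23 (4S,5R,10R)-12-acetoxy-11,14-dioxoabieta-6,8,12-trien-19,20-olide (target)
Conditions: Ac2O, pyridine, DMAP (cat.), CH2Cl2, 0 °C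
Reagents that add atoms: acetic anhydride, CC(=O)OC(C)=O
Why: O-acetylation of the acidic vinylogous-acid hydroxyl of the hydroxyquinone with acetic anhydride under nucleophilic catalysis.

Compound list
1 | methyl 2-oxocyclohexane-1-carboxylate | COC(=O)C1CCCCC1=O | starting material
2 | tert-butyl (2R)-2-{[2-(methoxycarbonyl)cyclohex-1-en-1-yl]amino}-3-methylbutanoate | COC(=O)C1=C(N[C@H](C(C)C)C(=O)OC(C)(C)C)CCCC1 | intermediate
3 | methyl (1S)-2-{[(2R)-1-tert-butoxy-3-methyl-1-oxobutan-2-yl]imino}-1-methylcyclohexane-1-carboxylate | COC(=O)[C@@]1(C)CCCCC1=N[C@H](C(C)C)C(=O)OC(C)(C)C | intermediate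
4 | methyl (1S)-1-methyl-2-oxocyclohexane-1-carboxylate | COC(=O)[C@@]1(C)CCCCC1=O | intermediate
5 | 1-tert-butyl 3-methyl (3S)-3-methyl-2-oxocyclohexane-1,3-dicarboxylate (C1 epimers and enol) | COC(=O)[C@@]1(C)CCCC(C(=O)OC(C)(C)C)C1=O | intermediate
6 | 1-tert-butyl 3-methyl (1R,3S)-1-(hydroxymethyl)-3-methyl-2-oxocyclohexane-1,3-dicarboxylate | COC(=O)[C@@]1(C)CCC[C@](CO)(C(=O)OC(C)(C)C)C1=O | intermediate
7 | tert-butyl (1S,5R)-1-methyl-2,9-dioxo-3-oxabicyclo[3.3.1]nonane-5-carboxylate | CC(C)(C)OC(=O)[C@]12CCC[C@](C)(C(=O)OC1)C2=O | intermediate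
8 | tert-butyl (1S,5S)-9-(methoxymethylidene)-1-methyl-2-oxo-3-oxabicyclo[3.3.1]nonane-5-carboxylate (alkene isomers) | CC(C)(C)OC(=O)[C@]12CCC[C@](C)(C(=O)OC1)C2=COC | intermediate
9 | tert-butyl (1S,5S,9R)-9-formyl-1-methyl-2-oxo-3-oxabicyclo[3.3.1]nonane-5-carboxylate (formyl on the carbocyclic side) | CC(C)(C)OC(=O)[C@]12CCC[C@](C)(C(=O)OC1)[C@H]2C=O | intermediate
10 | tert-butyl (1S,5S,9S)-9-formyl-1-methyl-2-oxo-3-oxabicyclo[3.3.1]nonane-5-carboxylate (formyl on the lactone side) | CC(C)(C)OC(=O)[C@]12CCC[C@](C)(C(=O)OC1)[C@@H]2C=O | intermediate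
11 | tert-butyl (1S,5S,9S)-9-ethynyl-1-methyl-2-oxo-3-oxabicyclo[3.3.1]nonane-5-carboxylate | CC(C)(C)OC(=O)[C@]12CCC[C@](C)(C(=O)OC1)[C@@H]2C#C | intermediate
12 | 1,2,4-trimethoxybenzene | COc1ccc(OC)c(OC)c1 | starting material
13 | (2,3,6-trimethoxyphenyl)lithium | COc1ccc(OC)c([Li])c1OC | intermediate
14 | 2-(2,3,6-trimethoxyphenyl)propan-2-ol | COc1ccc(OC)c(C(C)(C)O)c1OC | intermediate
15 | 1,2,4-trimethoxy-3-(propan-2-yl)benzene | COc1ccc(OC)c(C(C)C)c1OC | intermediate
16 | 1-iodo-2,4,5-trimethoxy-3-(propan-2-yl)benzene | COc1cc(I)c(OC)c(C(C)C)c1OC | intermediate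
17 | tert-butyl (1S,5S,9S)-1-methyl-2-oxo-9-{[2,4,5-trimethoxy-3-(propan-2-yl)phenyl]ethynyl}-3-oxabicyclo[3.3.1]nonane-5-carboxylate | CC(C)(C)OC(=O)[C@]12CCC[C@](C)(C(=O)OC1)[C@@H]2C#Cc1cc(OC)c(OC)c(C(C)C)c1OC | intermediate
18 | tert-butyl (1S,5S,9S)-1-methyl-2-oxo-9-{(Z)-2-[2,4,5-trimethoxy-3-(propan-2-yl)phenyl]ethenyl}-3-oxabicyclo[3.3.1]nonane-5-carboxylate | CC(C)(C)OC(=O)[C@]12CCC[C@](C)(C(=O)OC1)[C@@H]2/C=C\c1cc(OC)c(OC)c(C(C)C)c1OC | intermediate
19 | tert-butyl (1S,5S,9S)-9-{(Z)-2-[4-methoxy-3,6-dioxo-5-(propan-2-yl)cyclohexa-1,4-dien-1-yl]ethenyl}-1-methyl-2-oxo-3-oxabicyclo[3.3.1]nonane-5-carboxylate | CC(C)(C)OC(=O)[C@]12CCC[C@](C)(C(=O)OC1)[C@@H]2/C=C\C1=CC(=O)C(OC)=C(C(C)C)C1=O | intermediate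
20 | (1S,5S,9S)-9-{(Z)-2-[4-methoxy-3,6-dioxo-5-(propan-2-yl)cyclohexa-1,4-dien-1-yl]ethenyl}-1-methyl-2-oxo-3-oxabicyclo[3.3.1]nonane-5-carboxylic acid | O=C(O)[C@]12CCC[C@](C)(C(=O)OC1)[C@@H]2/C=C\C1=CC(=O)C(OC)=C(C(C)C)C1=O | intermediate
21 | (4S,5R,10R)-12-methoxy-11,14-dioxoabieta-6,8,12-trien-19,20-olide | COC1=C(C(C)C)C(=O)C2=C(C1=O)[C@]13CCC[C@](C)(C(=O)OC1)[C@@H]3C=C2 | intermediate
22 | (4S,5R,10R)-12-hydroxy-11,14-dioxoabieta-6,8,12-trien-19,20-olide | OC1=C(C(C)C)C(=O)C2=C(C1=O)[C@]13CCC[C@](C)(C(=O)OC1)[C@@H]3C=C2 | intermediate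
23 | (4S,5R,10R)-12-acetoxy-11,14-dioxoabieta-6,8,12-trien-19,20-olide | CC(=O)OC1=C(C(C)C)C(=O)C2=C(C1=O)[C@]13CCC[C@](C)(C(=O)OC1)[C@@H]3C=C2 | target

Total step count: 16. Longest linear sequence: 13 steps (steps 1–6 and 10–16); the arene branch (steps 7–9) joins at step 10.

Steps most likely to fail

Step 14. The ring closure may lose out to 5-exo ipso addition at C8, which the C12 methoxy group favours electronically, or to oxidation of the bridgehead radical and of the dienyl quinone by divalent silver and persulfate before the ring closes. The fallback leaves at acid 20 and returns at 21. Esterification of 20 with N-hydroxypyridine-2-thione (N-ethyl-N'-(3-dimethylaminopropyl)carbodiimide hydrochloride, DMAP cat., CH2Cl2, 0 °C, dark) would give the thiohydroxamate ester F1. Visible-light photolysis of F1 in dilute CH2Cl2 at 0 °C starts a non-oxidative Barton decarboxylation chain: the C10 radical adds to C9 and the adduct radical takes up the 2-pyridylthio group at C8 to give the dihydroquinone F2. Treatment of F2 with Et3N eliminates pyridine-2-thiol and gives 21.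

Step 6. Control of C5 may be incomplete, because the two aldehyde epimers differ little in energy and the alkyne could then form as a mixture at C5. The fallback leaves at aldehyde 10 (either epimer or the 9/10 mixture) and returns at alkyne 11. Pinnick oxidation (NaClO2, NaH2PO4, 2-methylbut-2-ene, t-BuOH/H2O) would give the C5 carboxylic acid F3. Silver-catalysed decarboxylative alkynylation (AgNO3, K2S2O8, 1-[(triisopropylsilyl)ethynyl]-1,2-benziodoxol-3(1H)-one, MeCN/H2O, 50 °C) passes both epimers through one planar C5 radical, which the bulky alkyne donor should meet on the more open lactone face, and gives the silyl alkyne F4. Bu4NF in THF then frees 11.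

Step 12. The Z styrene may isomerise to E through the arene radical cation, or tetravalent cerium may attack the electron-rich alkene. The fallback leaves at alkyne 11 and iodide 16 and returns at quinone ester 19. Trans-hydroboration of 11 ([Rh(cod)Cl]2, P(iPr)3, Et3N, pinacolborane, cyclohexane, rt) would give the Z-alkenylboronate F5. Oxidation of 16 with (NH4)2Ce(NO3)6 in MeCN/H2O gives the iodoquinone F6 before any alkene is present. Suzuki–Miyaura coupling of F5 with F6 (Pd(PPh3)4, CsF, 1,4-dioxane, 60 °C) proceeds with retention of the alkene geometry and gives 19.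

Further compounds
F1 | step 14 | 2-sulfanylidenepyridin-1(2H)-yl (1S,5S,9S)-9-{(Z)-2-[4-methoxy-3,6-dioxo-5-(propan-2-yl)cyclohexa-1,4-dien-1-yl]ethenyl}-1-methyl-2-oxo-3-oxabicyclo[3.3.1]nonane-5-carboxylate | O=C(ON1C=CC=CC1=S)[C@]12CCC[C@](C)(C(=O)OC1)[C@@H]2/C=C\C1=CC(=O)C(OC)=C(C(C)C)C1=O
F2 | step 14 | (4S,5R,10R)-12-methoxy-8-(pyridin-2-ylsulfanyl)-11,14-dioxoabieta-6,12-dien-19,20-olide (mixture at C8 and C9) | COC1=C(C(C)C)C(=O)C2(Sc4ccccn4)C(C1=O)[C@]13CCC[C@](C)(C(=O)OC1)[C@@H]3C=C2
F3 | step 6 | (1S,5S)-5-(tert-butoxycarbonyl)-1-methyl-2-oxo-3-oxabicyclo[3.3.1]nonane-9-carboxylic acid (both C9 epimers) | CC(C)(C)OC(=O)[C@]12CCC[C@](C)(C(=O)OC1)C2C(=O)O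
F4 | step 6 | tert-butyl (1S,5S,9S)-1-methyl-2-oxo-9-{[tri(propan-2-yl)silyl]ethynyl}-3-oxabicyclo[3.3.1]nonane-5-carboxylate | CC(C)(C)OC(=O)[C@]12CCC[C@](C)(C(=O)OC1)[C@@H]2C#C[Si](C(C)C)(C(C)C)C(C)C
F5 | step 12 | tert-butyl (1S,5S,9S)-1-methyl-2-oxo-9-[(Z)-2-(4,4,5,5-tetramethyl-1,3,2-dioxaborolan-2-yl)ethenyl]-3-oxabicyclo[3.3.1]nonane-5-carboxylate | CC(C)(C)OC(=O)[C@]12CCC[C@](C)(C(=O)OC1)[C@@H]2/C=C\B1OC(C)(C)C(C)(C)O1
F6 | step 12 | 5-iodo-2-methoxy-3-(propan-2-yl)cyclohexa-2,5-diene-1,4-dione | COC1=C(C(C)C)C(=O)C(I)=CC1=O
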